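## Retrosynthetic overview

1. C2–Cl / C3–Br: trans-diaxial bromochloride ⇐ chlorohydrin ⇐ ring-A epoxide (chloride opens at C2 with inversion; tertiary OH → Br with retention).
2. C9–OAc / C10–Br: cis-bromohydrin acetate ⇐ α-bromoketone ⇐ regiodefined C9=C10 silyl enol ether.
3. Key disconnection C6–C11 (spiro carbon next to the gem-dimethyl carbon): photochemical C–H abstraction and radical recombination in an acyclic dienone, carrying the limonene stereocentre into the spiro centre.
4. Dienone ⇐ (S)-limonene (lithiation of the isopropenyl methyl) + prenal.
5. Ring order: ring A is bought (limonene); ring B is closed photochemically; then ring B, then ring A are functionalised.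

Assumptions: the target is the (2S,3S,6R,9S,10R) isomer encoded by the SMILES. Atom numbers follow chamigrene numbering: ring A = C1–C6 (C6 spiro, C3 carries the methyl C15); ring B = C6–C11 (C7 carries the exocyclic methylene C14, C11 is gem-dimethyl). C6 of the target maps onto C4 of (S)-(−)-limonene, which is commercial and cheap.

## Route

**Step 1**
Reactants: 1, (S)-(−)-limonene; 2, 3-methylbut-2-enal (prenal)
Product: 3, 2-methyl-6-[(1S)-4-methylcyclohex-3-en-1-yl]hepta-2,6-dien-4-ol (about 1:1 at the carbinol carbon)
Conditions: n-BuLi, TMEDA, excess 1, 25 °C; then 2, THF, −78 °C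
Reagents that add atoms: none (both carbon fragments are the listed reactants)
Why: Allylic lithiation of limonene takes place at the isopropenyl methyl (known reaction) and leaves the C4–H stereocentre untouched; the symmetrical 2-substituted allyl-lithium then adds 1,2 to the aldehyde, and the new carbinol centre is erased in step 2.

**Step 2**
Reactants: 3
Product: 4, 2-methyl-6-[(1S)-4-methylcyclohex-3-en-1-yl]hepta-2,6-dien-4-one
Conditions: MnO2, CH2Cl2, 20 °C
Reagents that add atoms: none
Why: Allylic alcohol oxidation under neutral conditions gives the β,β-dimethyl enone while keeping the 1,1-disubstituted alkene out of conjugation and the ring stereocentre intact.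

**Step 3 (key step)**
Reactants: 4
Product: 5, (6R)-9-(trimethylsilyloxy)chamigra-2,7(14),9-triene (spiro[5.5]undecane; ring A 2-ene with 3-methyl; ring B with 7-methylidene, C9=C10 silyl enol ether, 11,11-dimethyl)
Conditions: hν (350 nm, Pyrex), trans-piperylene (2 M), C6H6 (5 mM, degassed), 10 °C; then lamp off, BSA, 20 °C
Reagents that add atoms: N,O-bis(trimethylsilyl)acetamide (BSA), CC(=N[Si](C)(C)C)O[Si](C)(C)C
Why: Proposed new method: n→π* excitation of the s-cis enone lets the singlet carbonyl oxygen abstract the weak tertiary allylic C6–H through a six-membered transition state (Norrish type II step), and the singlet allyl/1-hydroxyallyl biradical, which cannot fragment (cleavage would give an allene) and holds C11 next to C6 on the face the hydrogen left, should close 1,6 (C6–C11) rather than 1,4 before the tether rotates, so the limonene stereocentre is transferred with retention (6R), the exocyclic methylene is kept and the C9=C10 enol is silylated in the dark; piperylene quenches the triplet crossed [2+2] known for 1,5-dien-3-ones, and the competing photoenolisation via the Z-methyl and the 1,3-acyl shift are reversible or degenerate; the closest known reaction type is the Norrish–Yang photocyclisation (including memory-of-chirality cases), here extended to a vinylogous 1,6-closure that makes vicinal quaternary carbons.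

**Step 4**
Reactants: 5
Product: 6, (6R,10R)-10-bromochamigra-2,7(14)-dien-9-one
Conditions: NBS, NaHCO3, THF, −78 → 0 °C
Reagents that add atoms: N-bromosuccinimide, O=C1CCC(=O)N1Br
Why: Electrophilic bromination of the silyl enol ether can only occur at C10; attack anti to the ring-A methylene (C5) that sits axial on ring B gives the equatorial bromide cis to C1, which is also the thermodynamic epimer by analogy with elatol-type bromoketones, and a mixture can be equilibrated with catalytic pyridinium bromide.

**Step 5**
Reactants: 6
Product: 7, (6R,9S,10R)-10-bromochamigra-2,7(14)-dien-9-yl acetate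
Conditions: DIBAL-H, CH2Cl2, −78 °C; then Ac2O, pyridine, DMAP, −78 → 20 °C
Reagents that add atoms: acetic anhydride, CC(=O)OC(C)=O
Why: The bulky hydride attacks C9 equatorially, away from the axial C11 methyl, giving the axial alcohol cis to the equatorial bromine (the cis-bromohydrin outcome precedented for the elatol bromoketone); the aluminium alkoxide is acetylated in the same pot (reductive acetylation).

**Step 6**
Reactants: 7
Product: 8, (2R,3S,6R,9S,10R)-10-bromo-2,3-epoxychamigr-7(14)-en-9-yl acetate (oxirane anti to C7, syn to C11)
Conditions: mCPBA, NaHCO3, CH2Cl2, 0 °C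
Reagents that add atoms: m-chloroperbenzoic acid, O=C(OO)c1cccc(Cl)c1
Why: Prilezhaev epoxidation: the trisubstituted ring-A alkene is much more nucleophilic than the hindered C7 methylene, and the peracid approaches anti to the pseudo-axial C7/C14 unit on the spiro carbon.

**Step 7**
Reactants: 8
Product: 9, (2S,3S,6R,9S,10R)-10-bromo-2-chloro-3-hydroxychamigr-7(14)-en-9-yl acetate
Conditions: LiCl, AcOH, THF, 20–40 °C
Reagents that add atoms: lithium chloride, [Li+].[Cl-]
Why: Chloride opening of the epoxide (halohydrin formation): SN2 attack at the secondary C2 is also the trans-diaxial (Fürst–Plattner) mode for the conformer with C11 equatorial, so Cl enters with inversion on the C7 face and the tertiary C3–OH stays axial on the other face.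

**Step 8**
Reactants: 9
Product: 10, 9-acetylisoobtusol, (2S,3S,6R,9S,10R)-3,10-dibromo-2-chlorochamigr-7(14)-en-9-yl acetate
Conditions: TMSBr, 2-methyl-2-butene, CH2Cl2, −20 → 0 °C
Reagents that add atoms: bromotrimethylsilane, C[Si](C)(C)Br
Why: SN1 substitution of the tertiary alcohol with participation by the vicinal axial chlorine (chloronium-like ion): bromide adds axially, anti to C–Cl, giving the trans-diaxial bromochloride with retention at C3; the alkene additive scavenges HBr before it can add to the C7 methylene.

## Compound list

1 | (S)-(−)-limonene | CC1=CC[C@H](CC1)C(C)=C | starting material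
2 | 3-methylbut-2-enal (prenal) | CC(C)=CC=O | starting material
3 | 2-methyl-6-[(1S)-4-methylcyclohex-3-en-1-yl]hepta-2,6-dien-4-ol (carbinol epimers) | C=C(CC(O)C=C(C)C)[C@H]1CCC(C)=CC1 | intermediate
4 | 2-methyl-6-[(1S)-4-methylcyclohex-3-en-1-yl]hepta-2,6-dien-4-one | C=C(CC(=O)C=C(C)C)[C@H]1CCC(C)=CC1 | intermediate
5 | (6R)-9-(trimethylsilyloxy)chamigra-2,7(14),9-triene | C=C1CC(O[Si](C)(C)C)=CC(C)(C)[C@@]12CCC(C)=CC2 | intermediate
6 | (6R,10R)-10-bromochamigra-2,7(14)-dien-9-one | C=C1CC(=O)[C@H](Br)C(C)(C)[C@@]12CCC(C)=CC2 | intermediate
7 | (6R,9S,10R)-10-bromochamigra-2,7(14)-dien-9-yl acetate | C=C1C[C@H](OC(C)=O)[C@H](Br)C(C)(C)[C@@]12CCC(C)=CC2 | intermediate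
8 | (2R,3S,6R,9S,10R)-10-bromo-2,3-epoxychamigr-7(14)-en-9-yl acetate | C=C1C[C@H](OC(C)=O)[C@H](Br)C(C)(C)[C@@]12CC[C@]3(C)O[C@@H]3C2 | intermediate
9 | (2S,3S,6R,9S,10R)-10-bromo-2-chloro-3-hydroxychamigr-7(14)-en-9-yl acetate | C=C1C[C@H](OC(C)=O)[C@H](Br)C(C)(C)[C@@]12CC[C@](C)(O)[C@@H](Cl)C2 | intermediate
10 | 9-acetylisoobtusol | C=C1C[C@H](OC(C)=O)[C@H](Br)C(C)(C)[C@@]12CC[C@](C)(Br)[C@@H](Cl)C2 | target

## Summary

Total steps: 8. Longest linear sequence: 8.

Steps most likely to fail:

1. **Step 3 (proposed new photocyclisation).**
   - Risks: low quantum yield; triplet crossed [2+2]; coupling through the CH2 end of the allyl radical (non-spiro ring); 1,4-closure to a cyclobutanol; partial loss of configuration at C6.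
   - Fallback (known chemistry, substrate control instead of chirality memory): open (+)-trans-limonene oxide with LiCl/AcOH to place an axial Cl at C2, then ozonolyse the isopropenyl group to the methyl ketone. C-acylate with 3,3-dimethylacryloyl chloride (MgBr2·OEt2, i-Pr2NEt) to the 1,3-diketone and close ring B by acid-mediated 6-endo enol Michael addition anti to the axial chlorine. Bring in C14 by Stork–Danheiser methyl addition, return ring A to the epoxide with base, and rejoin at the bromoketone stage. This costs about four extra steps.

2. **Step 7 (chloride opening).**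
   - Risk: the C7 methylene shields the face of C2 that chloride must attack, so acid-promoted rearrangement of the epoxide may compete.
   - Fallback: isomerise epoxide 8 to the exocyclic allylic alcohol (C3=C15, C2–OH; Al(OiPr)3). Displace the C2–OH with inversion (PPh3/hexachloroacetone, SN2 without allylic shift), then add HBr in the Markovnikov sense across C3=C15, anti to chlorine.

3. **Step 8 (tertiary alcohol to bromide).**
   - Risks: the β-chloro tertiary alcohol may ionise slowly; HBr may add to the C7 methylene; E1 elimination.
   - Fallback: avoid the carbocation. Dehydrate 9 with Burgess reagent to the C3 exocyclic alkene and install H/Br by radical metal-hydride HAT hydrobromination (Co(salen), PhSiH3, TsBr), which should prefer the less hindered of the two 1,1-disubstituted alkenes.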